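**Assumption:** positions follow eremophilane numbering (ring A = C1–C5 and C10; ring B = C5–C10; C14 = methyl on C5; C15 = carbon on C4; C11–C13 = isopropenyl on C7); β is the face of the C5 methyl, α the opposite face; every compound from 3 on keeps the 5β-methyl of 1.

## Retrosynthetic overview

1. The two esters come off last (C3 senecioate after C9 tiglate), leaving a 3α,9α-dioxygenated 7βH,10αH-eremophil-11-en-8-one.
2. The C9 oxygen and the trans ring fusion both come from one 9-en-8-one: dissolving-metal reduction sets 10α-H and gives the C8–C9 enolate for hydroxylation.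
3. Key C–C disconnection C7–C11: the isopropenyl group is joined to the α′-carbon with both partners in nucleophile form (silyl dienol ether and isopropenylzinc); trivalent iodine turns the enol carbon into an enolonium electrophile.
4. C3–OH and C4–CH3 come from a C4 ketone by methylenation, allylic hydroxylation at C3 and hydroxyl-directed hydrogenation.
5. No ring is formed in the route: rings A and B, with the C5 quaternary centre, are bought fused as (S)-Wieland–Miescher ketone (enone ring = ring B, saturated ketone ring = ring A).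

## Route

Step 1
Reactants: 1 (S)-Wieland–Miescher ketone; 2 methyltriphenylphosphonium bromide
Product: 3 11,12,13-trinoreremophila-4(15),9-dien-8-one
Conditions: 2 (1.5 equiv), KOtBu (1.4 equiv), THF, 0 °C to rt
Reagents that add atoms: methyltriphenylphosphonium bromide (2), C[P+](c1ccccc1)(c1ccccc1)c1ccccc1.[Br-]
Why: Wittig methylenation; the ylide attacks the non-conjugated C4 ketone, which is far more electrophilic than the enone carbonyl (partly masked as its dienolate by the basic ylide), and no stereocentre is formed.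

Step 2
Reactants: 3 11,12,13-trinoreremophila-4(15),9-dien-8-one
Product: 4 3α-hydroxy-11,12,13-trinoreremophila-4(15),9-dien-8-one
Conditions: SeO2 (0.3 equiv), tBuOOH (2.5 equiv), CH2Cl2, 0 °C to rt
Reagents that add atoms: selenium dioxide, O=[Se]=O; tert-butyl hydroperoxide, CC(C)(C)OO
Why: Riley allylic hydroxylation (ene reaction at the exocyclic alkene, then [2,3]-sigmatropic shift) puts oxygen on C3, the only allylic CH2 because C5 is quaternary, from the α-face since the β-face of C3 is syn-axial to the C5 methyl, which sets 3α-OH.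

Step 3
Reactants: 4 3α-hydroxy-11,12,13-trinoreremophila-4(15),9-dien-8-one
Product: 5 3α-hydroxy-11,12,13-trinoreremophil-9-en-8-one
Conditions: H2 (1 atm), [Ir(cod)(PCy3)(py)]PF6 (3 mol %), CH2Cl2, 0 °C
Reagents that add atoms: none
Why: hydroxyl-directed homogeneous hydrogenation; the cationic iridium catalyst binds the allylic 3α-OH and adds H2 to the exocyclic alkene from the α-face (also the face away from the C5 methyl), which sets the 4β-methyl (4α-H), while the electron-poor trisubstituted enone alkene is left.

Step 4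
Reactants: 5 3α-hydroxy-11,12,13-trinoreremophil-9-en-8-one; 6 isopropenylmagnesium bromide
Product: 9 3α-(triethylsilyloxy)-7βH-eremophila-9,11-dien-8-one, via bis(triethylsilyl) dienol ether 7 (not isolated), via enolonium species 8 (not isolated)
Conditions: LiN(iPr)2 (2.2 equiv), Et3SiCl (2.5 equiv), THF, −78 to 0 °C; solvent switch to CH2Cl2; PhI(OAc)2 (1.2 equiv), BF3·OEt2 (1.5 equiv), −78 °C; then [CH2=C(CH3)]2Zn (2 equiv, from 6 and ZnCl2), −78 to −30 °C
Reagents that add atoms: chlorotriethylsilane, CC[Si](Cl)(CC)CC; isopropenylmagnesium bromide (6), C=C(C)[Mg]Br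
Why: Proposed new method: kinetic α′-deprotonation and O-silylation give the cross-conjugated silyl dienol ether 7, which the BF3-activated trivalent-iodine reagent converts into the O-bound enolonium species 8 with an electrophilic C7, and the isopropenylzinc nucleophile then bonds to C7 (direct attack or ligand coupling on iodine, with loss of iodobenzene) from the α-face opposite the syn-axial C5 methyl, which sets the equatorial 7α-isopropenyl group without any base that could move the new double bond into conjugation; closest known reaction type: oxidative umpolung α-alkylation of ketone enolates and silyl enol ethers with a hypervalent iodine reagent and dialkylzinc (enolonium chemistry).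

Step 5
Reactants: 9 3α-(triethylsilyloxy)-7βH-eremophila-9,11-dien-8-one
Product: 11 3α-(triethylsilyloxy)-8-(trimethylsilyloxy)-7βH,10αH-eremophila-8,11-diene, via lithium enolate 10 (not isolated)
Conditions: Li (2.5 equiv), tBuOH (1.0 equiv), NH3/THF, −78 °C; isoprene; NH3 evaporated; then Me3SiCl, Et3N, THF, −78 to 0 °C
Reagents that add atoms: chlorotrimethylsilane, C[Si](C)(C)Cl
Why: Birch-type dissolving-metal reduction of the enone; the β-carbanion is protonated axially at C10 to give the trans-fused 10α-H junction and the lithium enolate 10 with its double bond fixed at C8–C9, which is trapped on oxygen (Stork reductive silylation), while the isolated isopropenyl alkene and the silyl ether are not reduced.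

Step 6
Reactants: 11 3α-(triethylsilyloxy)-8-(trimethylsilyloxy)-7βH,10αH-eremophila-8,11-diene; 12 (E)-2-methylbut-2-enoyl chloride (tigloyl chloride)
Product: 16 3α-hydroxy-9α-[(E)-2-methylbut-2-enoyloxy]-7βH,10αH-eremophil-11-en-8-one, via potassium enolate 13 (not isolated), via potassium alkoxide 14 (not isolated), via triethylsilyl ether 15 (not isolated)
Conditions: KOtBu (1.05 equiv), THF, −20 °C; then 2-(phenylsulfonyl)-3-phenyloxaziridine (1.2 equiv), −78 °C; 12 (1.5 equiv), −78 to 0 °C; then 1 M HCl, MeOH, 0 °C
Reagents that add atoms: 2-(phenylsulfonyl)-3-phenyloxaziridine, O=S(=O)(N1OC1c1ccccc1)c1ccccc1; (E)-2-methylbut-2-enoyl chloride (12), C/C=C(\C)C(=O)Cl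
Why: KOtBu attacks silicon of the trimethylsilyl enol ether only (the hindered triethylsilyl alkyl ether is untouched) and releases the regiodefined potassium enolate 13 with aprotic tBuOSiMe3 as the only by-product, so no proton source can move the enolate; Davis hydroxylation with the N-sulfonyloxaziridine, which is cleaner for potassium than for lithium enolates, occurs on the α-face (the β-face of C9 is syn-axial to the C5 methyl) to give the equatorial 9α-alkoxide 14, which is acylated in the same flask before dilute acid removes the triethylsilyl group.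

Step 7
Reactants: 16 3α-hydroxy-9α-[(E)-2-methylbut-2-enoyloxy]-7βH,10αH-eremophil-11-en-8-one; 17 3-methylbut-2-enoic acid
Product: 18 3α-(3-methylbut-2-enoyloxy)-9α-[(E)-2-methylbut-2-enoyloxy]-7βH,10αH-eremophil-11-en-8-one (target CNP0164025.1)
Conditions: 17 (1.5 equiv), DCC (1.6 equiv), DMAP (0.2 equiv), CH2Cl2, 0 °C to rt
Reagents that add atoms: 3-methylbut-2-enoic acid (17), CC(C)=CC(=O)O
Why: Steglich esterification of the only free hydroxyl (equatorial 3α-OH) with retention at C3; the carbodiimide conditions avoid the vinylketene pathway that deconjugates the acid chloride and are too mild to epimerise C7 or C9 or to isomerise the isopropenyl ketone.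

## Compound list

1 | (S)-Wieland–Miescher ketone, (S)-8a-methyl-3,4,8,8a-tetrahydronaphthalene-1,6(2H,7H)-dione (commercial) | O=C1CC[C@]2(C)C(=O)CCCC2=C1 | starting material
2 | methyltriphenylphosphonium bromide | C[P+](c1ccccc1)(c1ccccc1)c1ccccc1.[Br-] | starting material
3 | 11,12,13-trinoreremophila-4(15),9-dien-8-one (5β-methyl, exocyclic methylene at C4) | O=C1CC[C@]2(C)C(=C)CCCC2=C1 | intermediate
4 | 3α-hydroxy-11,12,13-trinoreremophila-4(15),9-dien-8-one | O=C1CC[C@]2(C)C(=C)[C@H](O)CCC2=C1 | intermediate
5 | 3α-hydroxy-11,12,13-trinoreremophil-9-en-8-one (4β,5β-dimethyl) | O=C1CC[C@]2(C)[C@@H](C)[C@H](O)CCC2=C1 | intermediate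
6 | isopropenylmagnesium bromide | C=C(C)[Mg]Br | starting material
7 | 3α,8-bis(triethylsilyloxy)-11,12,13-trinoreremophila-7,9-diene | CC[Si](CC)(CC)OC1=CC[C@]2(C)[C@@H](C)[C@H](O[Si](CC)(CC)CC)CCC2=C1 | intermediate
8 | enolonium species, 8-[acetoxy(phenyl)-λ3-iodanyloxy]-3α-(triethylsilyloxy)-11,12,13-trinoreremophila-7,9-diene | CC(=O)OI(c1ccccc1)OC1=CC[C@]2(C)[C@@H](C)[C@H](O[Si](CC)(CC)CC)CCC2=C1 | intermediate
9 | 3α-(triethylsilyloxy)-7βH-eremophila-9,11-dien-8-one (7α-isopropenyl) | C=C(C)[C@@H]1C[C@]2(C)[C@@H](C)[C@H](O[Si](CC)(CC)CC)CCC2=CC1=O | intermediate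
10 | lithium 3α-(triethylsilyloxy)-7βH,10αH-eremophila-8,11-dien-8-olate | C=C(C)[C@@H]1C[C@]2(C)[C@@H](C)[C@H](O[Si](CC)(CC)CC)CC[C@H]2C=C1O[Li] | intermediate
11 | 3α-(triethylsilyloxy)-8-(trimethylsilyloxy)-7βH,10αH-eremophila-8,11-diene | C=C(C)[C@@H]1C[C@]2(C)[C@@H](C)[C@H](O[Si](CC)(CC)CC)CC[C@H]2C=C1O[Si](C)(C)C | intermediate
12 | (E)-2-methylbut-2-enoyl chloride (tigloyl chloride) | C/C=C(\C)C(=O)Cl | starting material
13 | potassium 3α-(triethylsilyloxy)-7βH,10αH-eremophila-8,11-dien-8-olate | C=C(C)[C@@H]1C[C@]2(C)[C@@H](C)[C@H](O[Si](CC)(CC)CC)CC[C@H]2C=C1O[K] | intermediate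
14 | potassium 8-oxo-3α-(triethylsilyloxy)-7βH,10αH-eremophil-11-en-9α-olate | C=C(C)[C@@H]1C[C@]2(C)[C@@H](C)[C@H](O[Si](CC)(CC)CC)CC[C@H]2[C@H](O[K])C1=O | intermediate
15 | 9α-[(E)-2-methylbut-2-enoyloxy]-3α-(triethylsilyloxy)-7βH,10αH-eremophil-11-en-8-one | C=C(C)[C@@H]1C[C@]2(C)[C@@H](C)[C@H](O[Si](CC)(CC)CC)CC[C@H]2[C@H](OC(=O)/C(C)=C/C)C1=O | intermediate
16 | 3α-hydroxy-9α-[(E)-2-methylbut-2-enoyloxy]-7βH,10αH-eremophil-11-en-8-one | C=C(C)[C@@H]1C[C@]2(C)[C@@H](C)[C@H](O)CC[C@H]2[C@H](OC(=O)/C(C)=C/C)C1=O | intermediate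
17 | 3-methylbut-2-enoic acid (senecioic acid) | CC(C)=CC(=O)O | starting material
18 | 3α-(3-methylbut-2-enoyloxy)-9α-[(E)-2-methylbut-2-enoyloxy]-7βH,10αH-eremophil-11-en-8-one (CNP0164025.1) | C=C(C)[C@@H]1C[C@]2(C)[C@@H](C)[C@H](OC(=O)C=C(C)C)CC[C@H]2[C@H](OC(=O)/C(C)=C/C)C1=O | target

## Step count and risks

Total step count: 7. Longest linear sequence: 7 steps (1 to 18).

**Step 4** is the most likely to fail: acetate may transfer instead of isopropenyl, or the enolonium may lose a proton to give the dienone. The fallback sets out from 5 and comes back at 9. Compound 5 is silylated as in step 4 to 7, which is brominated at C7 with N-bromosuccinimide (THF, −78 °C) to the isolable α′-bromo enone 7α-bromo-3α-(triethylsilyloxy)-11,12,13-trinoreremophil-9-en-8-one F3. F3, a stable enolonium equivalent, is then cross-coupled with CH2=C(CH3)ZnCl under NiCl2(dme)/4,4′-di-tert-butyl-2,2′-bipyridine catalysis. This Negishi coupling of a secondary α-bromo ketone runs through a C7 radical, so both C7 epimers converge on the 7α product 9.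

**Step 2** is the second risk: the facial selectivity at C3 is not certain and over-oxidation to the ketone is possible. The fallback sets out from 3 and comes back at 4. TsOH (benzene, 80 °C) moves the exocyclic double bond into the ring to give the trisubstituted alkene 11,12,13-trinoreremophila-3,9-dien-8-one F1. mCPBA epoxidises this electron-rich alkene on the α-face, away from the C5 methyl, to 3α,4α-epoxy-11,12,13-trinoreremophil-9-en-8-one F2. Diethylaluminium 2,2,6,6-tetramethylpiperidide, Et2AlN(C9H18), then removes a C15 proton in a syn-elimination and opens the epoxide to 4, with the 3α-oxygen fixed by the epoxide.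

**Step 6** is the third risk: the potassium enolate can add to the sulfonylimine by-product, acylation of the hindered alkoxide can be incomplete, and the basic alkoxide can epimerise C7 before it is trapped. The fallback sets out from 11 and comes back at 15. Rubottom oxidation of 11 with dimethyldioxirane (acetone, −78 °C) gives 3α-(triethylsilyloxy)-9α-(trimethylsilyloxy)-7βH,10αH-eremophil-11-en-8-one F4 without any enolate. Citric acid in MeOH cleaves only the trimethylsilyl ether to the isolated α-hydroxy ketone 9α-hydroxy-3α-(triethylsilyloxy)-7βH,10αH-eremophil-11-en-8-one F5. F5 is acylated with 12, pyridine and DMAP to give 15 as an isolated compound, which loses its triethylsilyl group with HCl in MeOH as in step 6 to give 16.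

Further compounds
F1 | step 2 | 11,12,13-trinoreremophila-3,9-dien-8-one | O=C1CC[C@]2(C)C(C)=CCCC2=C1
F2 | step 2 | 3α,4α-epoxy-11,12,13-trinoreremophil-9-en-8-one | O=C1CC[C@]2(C)[C@]3(C)O[C@@H]3CCC2=C1
F3 | step 4 | 7α-bromo-3α-(triethylsilyloxy)-11,12,13-trinoreremophil-9-en-8-one | Br[C@@H]1C[C@]2(C)[C@@H](C)[C@H](O[Si](CC)(CC)CC)CCC2=CC1=O
F4 | step 6 | 3α-(triethylsilyloxy)-9α-(trimethylsilyloxy)-7βH,10αH-eremophil-11-en-8-one | C=C(C)[C@@H]1C[C@]2(C)[C@@H](C)[C@H](O[Si](CC)(CC)CC)CC[C@H]2[C@H](O[Si](C)(C)C)C1=O
F5 | step 6 | 9α-hydroxy-3α-(triethylsilyloxy)-7βH,10αH-eremophil-11-en-8-one | C=C(C)[C@@H]1C[C@]2(C)[C@@H](C)[C@H](O[Si](CC)(CC)CC)CC[C@H]2[C@H](O)C1=O
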